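Target **17** ⇐ **16** by O-demethylation ⇐ chromone **14** + PhB(OH)2 **15** (asymmetric 1,4-addition sets C2, ring C) ⇐ **12** ⇐ **11** (C-acetylation at C4a, then formylation and closure from the freed C8a–OH).
**11** ⇐ lactone **7** + dimethylketene dimer **8**: ring D is cut at C2'–C1' and C4'–C3' (key step).
Feature: ring D is a 4,4,6,6-tetramethylcyclohexane-1,3,5-trione whose only non-quaternary carbon, C2', sits on the C8 methine. C1'(=O)–C6'Me2–C5'(=O)–C4'Me2 is one molecule of **8**, and C2'–C3'(=O) is the CH2–C(=O)–O of a dihydrocoumarin closed on the C8a oxygen of ring A.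
**7** ⇐ **6** ⇐ coumarin **5** (CuH conjugate reduction sets the methine carbon) ⇐ phenol **3** + keto ester **4** (Pechmann) ⇐ **1** (C–H borylation and oxidation).
Ring order: ring A is bought; temporary lactone ring (step 2); ring D (step 5, lactone consumed); ring C (steps 7 and 8).

Key step: step 5

Locants: ring A and C atoms carry flavanone locants (O1, C2–C8a). For the lactones **5**–**10** chroman-2-one locants are used: lactone C4 is the later methine carbon, lactone C8a is flavanone C8a, lactone C8 is flavanone C4a. Ring D atoms are primed (C2' bears the methine).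

Assumption: the sense of induction in steps 3 and 8 is assigned by analogy with simpler substrates; if a first run shows the other sense, the antipodal ligand is used and nothing else changes.

Step 1
Reactants: 1 2,6-dimethoxytoluene
Product: 3 3,5-dimethoxy-4-methylphenol, via pinacol boronate 2 (not isolated)
Conditions: [Ir(OMe)(cod)]2 (1.5 mol %), 4,4'-di-tert-butyl-2,2'-bipyridine (3 mol %), B2pin2 (1.0 equiv), THF, 80 °C; then KHSO5, acetone–H2O, rt
Reagents that add atoms: bis(pinacolato)diboron CC1(C)OB(OC1(C)C)B2OC(C)(C)C(C)(C)O2 (boron and pinacol of 2); potassium peroxymonosulfate [K+].OOS(=O)(=O)[O-] (phenol oxygen of 3)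
Why: Iridium-catalysed C–H borylation is steered by sterics to the only ring C–H of 1 without an ortho substituent (para to the methyl group), and oxidation of the C–B bond of 2 in the same flask should give the symmetric phenol.

Step 2
Reactants: 3 3,5-dimethoxy-4-methylphenol; 4 ethyl 5-methyl-3-oxohexanoate
Product: 5 5,7-dimethoxy-6-methyl-4-(2-methylpropyl)-2H-chromen-2-one
Conditions: CF3CO2H (neat), 60 °C
Reagents that add atoms: none
Why: Pechmann condensation (transesterification, Friedel–Crafts-type closure, dehydration) on a phloroglucinol-type phenol whose two free ortho carbons are equivalent by symmetry, so only one coumarin, with the isobutyl group at C4, can form.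

Step 3
Reactants: 5 5,7-dimethoxy-6-methyl-4-(2-methylpropyl)-2H-chromen-2-one
Product: 6 (4R)-5,7-dimethoxy-6-methyl-4-(2-methylpropyl)-3,4-dihydro-2H-chromen-2-ol (both C2 anomers)
Conditions: Cu(OAc)2·H2O (3 mol %), (S)-DTBM-SEGPHOS (3 mol %), (EtO)2MeSiH (4 equiv), t-BuOH (1 equiv), toluene, rt; aq. NH4F
Reagents that add atoms: none
Why: Asymmetric CuH conjugate reduction delivers hydride to C4 from the face chosen by the chiral bisphosphine, which sets C4 as R; the aryl lactone formed first is expected to be reduced on to the lactol, as is usual for coumarins, and excess silane makes this complete so that one product is handled.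

Step 4
Reactants: 6 (4R)-5,7-dimethoxy-6-methyl-4-(2-methylpropyl)-3,4-dihydro-2H-chromen-2-ol
Product: 7 (4R)-5,7-dimethoxy-6-methyl-4-(2-methylpropyl)-3,4-dihydro-2H-chromen-2-one
Conditions: (n-Pr4N)RuO4 (5 mol %), N-methylmorpholine N-oxide (1.5 equiv), 4 Å MS, CH2Cl2, rt
Reagents that add atoms: none
Why: Ley–Griffith oxidation of the cyclic hemiacetal to the lactone under neutral conditions; C4 is not alpha to the carbonyl group and cannot epimerise.

Step 5
Reactants: 7 (4R)-5,7-dimethoxy-6-methyl-4-(2-methylpropyl)-3,4-dihydro-2H-chromen-2-one; 8 2,2,4,4-tetramethylcyclobutane-1,3-dione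
Product: 11 3-hydroxy-2-[(1S)-1-(6-hydroxy-2,4-dimethoxy-3-methylphenyl)-3-methylbutyl]-4,4,6,6-tetramethylcyclohex-2-ene-1,5-dione, via aldol adduct 9 (not isolated), via keto lactone 10 (not isolated)
Conditions: LiN(i-Pr)2 (1.05 equiv), THF, −78 °C; 8 (1.0 equiv), −78 → −20 °C; LiN(i-Pr)2 (1.5 equiv), −78 °C → rt; 1 M HCl, 0 °C
Reagents that add atoms: none
Why: Proposed new method: LiN(i-Pr)2 removes a C3 proton of 7, the only acidic C–H of either partner, and the ester enolate adds to a carbonyl group of 8; the strained cyclobutoxide 9 then opens by retro-aldol cleavage of a C(O)–CMe2 ring bond, and the tertiary ketone enolate so formed is quenched by the C3–H that now lies between two carbonyl groups, leaving the enolate of keto lactone 10. The second charge of base removes the isopropyl methine proton, and the dianion closes ring D by C-acylation of its tertiary enolate carbon at the lactone carbonyl C2 (6-exo-trig, or 6-exo-dig if the aryl keto ester enolate first expels the aryloxide to an acylketene), which forms the second C–C bond and frees the C8a oxygen as a phenoxide. The closest known reactions are the ring opening of 8 by alkoxides and carbanions to 2,2,4-trimethyl-3-oxopentanoyl derivatives, the aldol addition of aryl ester enolates to ketones, and the Dieckmann or Claisen closure of triketones onto esters; their combination on a lactone enolate is without precedent. No stereocentre is created: C4 of 7 is never deprotonated and becomes the methine of 11 unchanged in space, its descriptor turning from R to S only because ring D outranks the aryl group. The selectivities needed are addition at carbon to 8 (its carbonyl groups are equivalent and it has no alpha-hydrogen), fragmentation of the aldolate in preference to reversal (only ring opening relieves the four-ring strain and is irreversible), and C- over O-acylation in the closure, which should be settled thermodynamically because the triketone enolate is by far the most stable anion and an enol lactone would be reopened by the aryloxide.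

Step 6
Reactants: 11 3-hydroxy-2-[(1S)-1-(6-hydroxy-2,4-dimethoxy-3-methylphenyl)-3-methylbutyl]-4,4,6,6-tetramethylcyclohex-2-ene-1,5-dione
Product: 12 2-[(1S)-1-(3-acetyl-2-hydroxy-4,6-dimethoxy-5-methylphenyl)-3-methylbutyl]-3-hydroxy-4,4,6,6-tetramethylcyclohex-2-ene-1,5-dione
Conditions: AcCl (1.3 equiv), TiCl4 (3 equiv), CH2Cl2, −20 °C → rt; 1 M HCl
Reagents that add atoms: acetyl chloride CC(Cl)=O
Why: Titanium-mediated ortho Friedel–Crafts acylation of a phenol: C4a is the only unsubstituted ring carbon, lies ortho to the titanium-bound C8a oxygen and is activated by three oxygen substituents, the methyl ethers are stable to TiCl4 at this temperature, and ring D, a cyclic triketone that cannot chelate, stays as its enol (an enol acetate, if formed, is hydrolysed in the acidic work-up).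

Step 7
Reactants: 12 2-[(1S)-1-(3-acetyl-2-hydroxy-4,6-dimethoxy-5-methylphenyl)-3-methylbutyl]-3-hydroxy-4,4,6,6-tetramethylcyclohex-2-ene-1,5-dione
Product: 14 8-[(1S)-1-(2-hydroxy-3,3,5,5-tetramethyl-4,6-dioxocyclohex-1-en-1-yl)-3-methylbutyl]-5,7-dimethoxy-6-methyl-4H-chromen-4-one, via keto aldehyde 13 (not isolated)
Conditions: NaH (6 equiv), HCO2Et (10 equiv), THF, 0 °C → rt; then AcOH, conc. HCl (cat.), rt
Reagents that add atoms: ethyl formate CCOC=O
Why: Claisen formylation of the only enolisable ketone (ring D and the phenol are present as inert sodium salts), then acid-catalysed hemiacetal formation from the C8a–OH and dehydration, is the classical chromone synthesis from 2-hydroxyacetophenones and closes the achiral form of ring C.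

Step 8
Reactants: 14 8-[(1S)-1-(2-hydroxy-3,3,5,5-tetramethyl-4,6-dioxocyclohex-1-en-1-yl)-3-methylbutyl]-5,7-dimethoxy-6-methyl-4H-chromen-4-one; 15 phenylboronic acid (3 equiv)
Product: 16 (2R)-8-[(1S)-1-(2-hydroxy-3,3,5,5-tetramethyl-4,6-dioxocyclohex-1-en-1-yl)-3-methylbutyl]-5,7-dimethoxy-6-methyl-2-phenyl-2,3-dihydro-4H-chromen-4-one
Conditions: Pd(OCOCF3)2 (10 mol %), (S)-t-BuPyOx (12 mol %), NH4PF6 (30 mol %), H2O (5 equiv), ClCH2CH2Cl, 60 °C
Reagents that add atoms: none
Why: Pd-catalysed asymmetric conjugate addition of an arylboronic acid to a chromone (aryl–Pd insertion into C2=C3, protonolysis of the palladium enolate), in which the pyridine–oxazoline ligand, not the remote side-chain centre, should select the face of C2 and give the 2R flavanone under weakly acidic conditions that do not open ring C.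

Step 9
Reactants: 16 (2R)-8-[(1S)-1-(2-hydroxy-3,3,5,5-tetramethyl-4,6-dioxocyclohex-1-en-1-yl)-3-methylbutyl]-5,7-dimethoxy-6-methyl-2-phenyl-2,3-dihydro-4H-chromen-4-one
Product: 17 (2R)-5,7-dihydroxy-8-[(1S)-1-(2-hydroxy-3,3,5,5-tetramethyl-4,6-dioxocyclohex-1-en-1-yl)-3-methylbutyl]-6-methyl-2-phenyl-2,3-dihydro-4H-chromen-4-one (CNP0249552.1)
Conditions: BBr3 (5 equiv), CH2Cl2, −78 → 0 °C; H2O, 0 °C
Reagents that add atoms: none
Why: BBr3 ether cleavage, fast at the C5 methoxy group through chelation with the C4 carbonyl group and at the C7 methoxy group because its two ortho substituents twist it out of the ring plane, run and quenched cold so that ring C is not opened and no pyran closes between the C7–OH and ring D.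

Compound list
1 | 2,6-dimethoxytoluene | COc1cccc(OC)c1C | starting material
2 | 2-(3,5-dimethoxy-4-methylphenyl)-4,4,5,5-tetramethyl-1,3,2-dioxaborolane | COc1cc(cc(OC)c1C)B1OC(C)(C)C(C)(C)O1 | intermediate
3 | 3,5-dimethoxy-4-methylphenol | COc1cc(O)cc(OC)c1C | intermediate
4 | ethyl 5-methyl-3-oxohexanoate | CCOC(=O)CC(=O)CC(C)C | starting material
5 | 5,7-dimethoxy-6-methyl-4-(2-methylpropyl)-2H-chromen-2-one | COc1cc2OC(=O)C=C(CC(C)C)c2c(OC)c1C | intermediate
6 | (4R)-5,7-dimethoxy-6-methyl-4-(2-methylpropyl)-3,4-dihydro-2H-chromen-2-ol (both C2 anomers) | COc1cc2OC(O)C[C@@H](CC(C)C)c2c(OC)c1C | intermediate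
7 | (4R)-5,7-dimethoxy-6-methyl-4-(2-methylpropyl)-3,4-dihydro-2H-chromen-2-one | COc1cc2OC(=O)C[C@@H](CC(C)C)c2c(OC)c1C | intermediate
8 | 2,2,4,4-tetramethylcyclobutane-1,3-dione | CC1(C)C(=O)C(C)(C)C1=O | starting material
9 | (4R)-3-(1-hydroxy-2,2,4,4-tetramethyl-3-oxocyclobutyl)-5,7-dimethoxy-6-methyl-4-(2-methylpropyl)-3,4-dihydro-2H-chromen-2-one (lithium alkoxide in the flask; C3 not defined) | COc1cc2OC(=O)C(C3(O)C(C)(C)C(=O)C3(C)C)[C@@H](CC(C)C)c2c(OC)c1C | intermediate
10 | (4R)-5,7-dimethoxy-6-methyl-4-(2-methylpropyl)-3-(2,2,4-trimethyl-3-oxopentanoyl)-3,4-dihydro-2H-chromen-2-one (lithium enolate in the flask) | COc1cc2OC(=O)C(C(=O)C(C)(C)C(=O)C(C)C)[C@@H](CC(C)C)c2c(OC)c1C | intermediate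
11 | 3-hydroxy-2-[(1S)-1-(6-hydroxy-2,4-dimethoxy-3-methylphenyl)-3-methylbutyl]-4,4,6,6-tetramethylcyclohex-2-ene-1,5-dione | COc1cc(O)c([C@H](CC(C)C)C2=C(O)C(C)(C)C(=O)C(C)(C)C2=O)c(OC)c1C | intermediate
12 | 2-[(1S)-1-(3-acetyl-2-hydroxy-4,6-dimethoxy-5-methylphenyl)-3-methylbutyl]-3-hydroxy-4,4,6,6-tetramethylcyclohex-2-ene-1,5-dione | COc1c(C(C)=O)c(O)c([C@H](CC(C)C)C2=C(O)C(C)(C)C(=O)C(C)(C)C2=O)c(OC)c1C | intermediate
13 | 3-{2-hydroxy-3-[(1S)-1-(2-hydroxy-3,3,5,5-tetramethyl-4,6-dioxocyclohex-1-en-1-yl)-3-methylbutyl]-4,6-dimethoxy-5-methylphenyl}-3-oxopropanal (sodium salt in the flask) | COc1c(C(=O)CC=O)c(O)c([C@H](CC(C)C)C2=C(O)C(C)(C)C(=O)C(C)(C)C2=O)c(OC)c1C | intermediate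
14 | 8-[(1S)-1-(2-hydroxy-3,3,5,5-tetramethyl-4,6-dioxocyclohex-1-en-1-yl)-3-methylbutyl]-5,7-dimethoxy-6-methyl-4H-chromen-4-one | COc1c(C)c(OC)c([C@H](CC(C)C)C3=C(O)C(C)(C)C(=O)C(C)(C)C3=O)c2OC=CC(=O)c12 | intermediate
15 | phenylboronic acid | OB(O)c1ccccc1 | starting material
16 | (2R)-8-[(1S)-1-(2-hydroxy-3,3,5,5-tetramethyl-4,6-dioxocyclohex-1-en-1-yl)-3-methylbutyl]-5,7-dimethoxy-6-methyl-2-phenyl-2,3-dihydro-4H-chromen-4-one | COc1c(C)c(OC)c([C@H](CC(C)C)C3=C(O)C(C)(C)C(=O)C(C)(C)C3=O)c2O[C@@H](c4ccccc4)CC(=O)c12 | intermediate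
17 | (2R)-5,7-dihydroxy-8-[(1S)-1-(2-hydroxy-3,3,5,5-tetramethyl-4,6-dioxocyclohex-1-en-1-yl)-3-methylbutyl]-6-methyl-2-phenyl-2,3-dihydro-4H-chromen-4-one | Cc1c(O)c2c(c([C@H](CC(C)C)C3=C(O)C(C)(C)C(=O)C(C)(C)C3=O)c1O)O[C@@H](c1ccccc1)CC2=O | target

Total step count: 9
Longest linear sequence: 9 steps (1 to 17)

Steps most likely to fail

Step 5 (key step). The hindered ester enolate may add only slowly or reversibly to the doubly neopentyl ketone. The aldolate may acylate itself on the aryl ester (closing a beta-lactone with loss of the aryloxide) instead of fragmenting. The second enolisation at the isopropyl methine may be incomplete, so that the sequence stops at the keto lactone. Fallback with known chemistry, from 7: the lithium enolate (LiN(SiMe3)2, 2.1 equiv, THF, −78 °C) is C-acylated in a Claisen-type reaction with 2,2,4-trimethyl-3-oxopentanoyl chloride, a known acid chloride made from the lactone dimer of dimethylketene and HCl. Keto lactone 10 is then isolated, so no ring opening of 8 is needed. Ring D is closed in a separate Dieckmann condensation with KN(SiMe3)2 (2.5 equiv, THF, 0 °C → rt), and the route is rejoined at 11. This fallback makes no compound outside the list (F0).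

Step 3. Hydride delivery to C4 may be slow, because C4 is deactivated by the 5- and 7-methoxy groups and crowded by the peri 5-methoxy group. Facial selectivity on a 4-alkyl-5-alkoxycoumarin may also be poor. Fallback, from 3: Pd(OAc)2-catalysed hydroarylation of ethyl propiolate in CF3CO2H with lactonisation should give the 4-unsubstituted coumarin 5,7-dimethoxy-6-methyl-2H-chromen-2-one F1. Copper-catalysed asymmetric conjugate addition of i-BuMgBr (CuBr·SMe2, Josiphos-type ferrocenyl bisphosphine, CH2Cl2, −72 °C) then forms the C4–isobutyl bond and the stereocentre together. The route is rejoined at 7; compounds 5 and 6 are bypassed.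

Step 9. Lewis-acid-promoted beta-elimination may open ring C, which would erase C2 and allow re-closure onto the freed C5 oxygen. Dehydrative pyran closure between the new C7–OH and ring D is a second risk. Fallback, from 14: both ethers are cleaved with BBr3 (CH2Cl2, −78 → 0 °C) at the achiral chromone stage, giving 5,7-dihydroxy-8-[(1S)-1-(2-hydroxy-3,3,5,5-tetramethyl-4,6-dioxocyclohex-1-en-1-yl)-3-methylbutyl]-6-methyl-4H-chromen-4-one F2. The conjugate addition of 15 under the conditions of step 8 is then run last, so that no Lewis acid follows the creation of C2. The route is rejoined at 17.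

Further compounds
F0 | step 5 | none | none
F1 | step 3 | 5,7-dimethoxy-6-methyl-2H-chromen-2-one | COc1cc2OC(=O)C=Cc2c(OC)c1C
F2 | step 9 | 5,7-dihydroxy-8-[(1S)-1-(2-hydroxy-3,3,5,5-tetramethyl-4,6-dioxocyclohex-1-en-1-yl)-3-methylbutyl]-6-methyl-4H-chromen-4-one | Cc1c(O)c2c(c([C@H](CC(C)C)C3=C(O)C(C)(C)C(=O)C(C)(C)C3=O)c1O)OC=CC2=O
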